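- At 40 h I read G in each flask, and I want to know how the X used divides between G and Z.

- ranking by amount of G, in percent of the Q charged, from high to low, at 40 h (theta / gamma / zeta / delta / alpha / epsilon)
- the amount of G, in percent of the Q charged of the flask you put first, at 40 h
- the amount of G, in percent of the Q charged of the flask you put last, at 40 h

| setting | east | north | theta | gamma | zeta | delta | alpha | epsilon |
|---|---|---|---|---|---|---|---|---|
| Q | 0.81 M | 0.27 M | 0.54 M | 0.54 M | 0.54 M | 0.54 M | 0.54 M | 0.54 M |
| X | 0.81 M | 0.81 M | 0.500 M | 0.500 M | 0.810 M | 0.810 M | 0.810 M | 0.500 M |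
| temperature | 0 °C | 0 °C | −20 °C | −15 °C | 0 °C | −20 °C | −15 °C | 0 °C |
| remark | run made earlier | run made earlier |  |  |  |  |  |  |
| time |  |  | 40 h | 40 h | 40 h | 40 h | 40 h | 40 h |

| run | time / h | G / % | Q / % |
|---|---|---|---|
| east | 1.50 | 34.9 | 58.1 |
| east | 3.00 | 50.7 | 37.3 |
| east | 5.00 | 60.3 | 23.2 |
| east | 6.00 | 63.2 | 19.2 |
| east | 8.00 | 65.8 | 13.4 |
| north | 0.667 | 20.1 | 75.8 |
| north | 1.33 | 35.2 | 59.2 |
| north | 2.50 | 53.5 | 38.1 |
| north | 4.00 | 67.0 | 21.9 |
| north | 8.00 | 80.4 | 5.3 |

(standard deviation of a reading: 0.3 percentage points)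

- On the list of suspects, X + D gives G and X + E gives Z, so I count one X for every Q that goes, by either path.
- In epsilon the charge allows 0.926 X per Q, which makes X the limiting reagent, and 7.41 % of the Q charged should stay outside G and Z.
- The north run has X to spare, so I can freeze [X] there at the middle of its range, 0.682 M.
- At its last reading 94.7 % of Q has gone and 14.3 % of the charge is unaccounted for, which I count as Z.
- From this I take s, the [X] at which G and Z form equally, as 0.121 M, a reading that carries the scatter. Each X used then makes G with the share [X]/([X]+s), a selectivity that falls as [X] falls.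
- One extreme of epsilon keeps [X] at its charge, and G comes to 74.5 %.
- The other extreme lets the share fall in a straight line to nil, and G comes to 37.2 %.
- The share [X]/([X]+s) bows above that line, so I put epsilon between the two. Summing the share from the charge down to nil leaves 0.302 M of G, which is 55.9 % of the Q charged.
- The same sum for zeta, with Q taken to its end, gives 80.5 %.
- Both earlier runs stand at 0 °C, so I have no reckoned number for the cold flasks.
- The forecast reads zeta > alpha > delta > epsilon > gamma > theta, with 80 % first and 45 % last, and says “Temperature is a guess”.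
- The flasks give alpha > zeta > delta > gamma > theta > epsilon, with zeta at 80.8 %, alpha at 88.6 % and epsilon at 57.9 %.

    Q ⇌ D (K = 0.00320, k = 0.750 h⁻¹, Ea = 83.0 kJ mol⁻¹, ΔH = −79.0 kJ mol⁻¹)
    D ⇌ E (K = 1.10, k = 37.0 h⁻¹, Ea = 76.0 kJ mol⁻¹, ΔH = −58.0 kJ mol⁻¹)
    X + D → G (k = 300 L mol⁻¹ h⁻¹, Ea = 37.0 kJ mol⁻¹)
    X + E → Z (k = 2000 L mol⁻¹ h⁻¹, Ea = 41.0 kJ mol⁻¹)
    (constants at 0 °C)

- Epsilon ends with 0 % of its X charge and 7.36 % of Q, beside 34.7 % of Z. The loss of D to E, both ways, is the main reason that G stops there: with that step taken away, epsilon reaches 90.4 %. The same s and the same fall of [X], in a neighbour flask like epsilon but with 1.4 M of Q, give 21.6 % of G and leave 64.3 % of the Q charged outside G and Z. That neighbour flask holds 63.9 % of Q and gives 22.4 % of G.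

The readings come from a simulation on assumed constants; scatter was added.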